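**Plan**

1. Ring numbering: C1″ carries the methyl, C2″ is the ring CH=, C3″ the chalcone-bearing aryl, C4″ the aroyl, C5″ the 2,4-dihydroxyphenyl, C6″ the CH2. The retrosynthesis opens the cyclohexene by retro-[4+2]: C5″–C6″ and C3″–C4″ are cut and the C1″=C2″ double bond goes back into a 1,3-diene. This gives the 2′-hydroxychalcone 11 (dienophile) and the dehydroprenyl chalcone 15 (diene). In the forward sense one event makes the C1″=C2″ double bond and the C5″–C6″ bond, together with C3″–C4″.
2. The feature that allows this is the cyclohexene itself. Its C1″=C2″ double bond lies across the ring from the C4″–C5″ bond, and the C4″ ketone sits on an aryl ring with an ortho hydroxyl, which is a handle for boron chelation. The trans C4″-aroyl/C5″-aryl and cis C3″-aryl/C4″-aroyl relations are those of an endo addition of an E-diene to an E-enone, as in the presumed biosynthesis.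
3. Both partners are cut at the aryl–alkenyl bond (C3′ of the resorcinol ketone ring) back to one 3′-iodochalcone 7. Compound 7 is cut at its enone C=C (Claisen–Schmidt) to iodoketone 3 and aldehyde 5.
4. Forward order: iodination, chalcone formation, exchange of MOM for acetate, two cross-couplings at C3′ (alkenyl for 11; hydroxyalkenyl then dehydration for 15). The only new ring, the cyclohexene, arises in step 12, and global deacetylation ends the route.
5. Stereochemistry: all three stereocentres (3″S,4″R,5″S) are set in step 12. Trans C4″/C5″ comes from the E-enone, cis C3″/C4″ from the endo transition state, and the absolute sense from the chiral diolate on boron. Alkene geometries come from the condensation, syn-hydrostannation and the Heck reaction.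

Key step: step 12

Assumption: the (R)-enantiomer of the biaryl diol is taken to shield the face of the boron-bound enone that leads to the (3″S,4″R,5″S) series; if the sense of induction is the reverse, the (S)-diol is used and nothing else changes.

**Route**

Step 1
Reactants: 1 2,4-dihydroxyacetophenone
Product: 2 1-(2,4-dihydroxy-3-iodophenyl)ethan-1-one
Conditions: I2, HIO3, EtOH–H2O, 35–40 °C
Reagents that add atoms: iodine II; iodic acid OI(=O)=O
Why: Electrophilic aromatic iodination, with HIO3 returning the iodide to the active iodine level, should occur at C3, the position ortho to both hydroxyl groups of the resorcinol ketone.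

Step 2
Reactants: 2 1-(2,4-dihydroxy-3-iodophenyl)ethan-1-one
Product: 3 1-[2-hydroxy-3-iodo-4-(methoxymethoxy)phenyl]ethan-1-one
Conditions: MOMCl (1.1 equiv), K2CO3, acetone, 0 °C → rt
Reagents that add atoms: chloromethyl methyl ether COCCl
Why: Williamson-type O-alkylation should take only the 4-hydroxyl, because the 2-hydroxyl is held in a hydrogen bond to the acetyl carbonyl.

Step 3
Reactants: 4 2,4-dihydroxybenzaldehyde
Product: 5 2,4-bis(methoxymethoxy)benzaldehyde
Conditions: MOMCl (2.5 equiv), K2CO3, acetone, reflux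
Reagents that add atoms: chloromethyl methyl ether COCCl
Why: Exhaustive O-alkylation masks both phenols so that the aldehyde stays electrophilic (no phenoxide donation) in the base-mediated condensation that follows.

Step 4
Reactants: 3 1-[2-hydroxy-3-iodo-4-(methoxymethoxy)phenyl]ethan-1-one; 5 2,4-bis(methoxymethoxy)benzaldehyde
Product: 6 (E)-3-[2,4-bis(methoxymethoxy)phenyl]-1-[2-hydroxy-3-iodo-4-(methoxymethoxy)phenyl]prop-2-en-1-one
Conditions: KOH (aq.), EtOH, rt
Reagents that add atoms: none
Why: Claisen–Schmidt condensation (aldol addition, then E1cB loss of water) should give the thermodynamically preferred E-enone, and the MOM ethers and the aryl iodide are inert to hydroxide at room temperature.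

Step 5
Reactants: 6 (E)-3-[2,4-bis(methoxymethoxy)phenyl]-1-[2-hydroxy-3-iodo-4-(methoxymethoxy)phenyl]prop-2-en-1-one
Product: 7 (E)-1-(2,4-dihydroxy-3-iodophenyl)-3-(2,4-dihydroxyphenyl)prop-2-en-1-one
Conditions: HCl (3 M aq.), MeOH, 50 °C, dark
Reagents that add atoms: none
Why: Acid-catalysed acetal methanolysis removes the three MOM groups before any acid-sensitive side chain is present, and a short reaction time without light limits enone isomerisation and closure to flavanone or flavylium.

Step 6
Reactants: 7 (E)-1-(2,4-dihydroxy-3-iodophenyl)-3-(2,4-dihydroxyphenyl)prop-2-en-1-one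
Product: 8 (E)-1-(4-acetoxy-2-hydroxy-3-iodophenyl)-3-(2,4-diacetoxyphenyl)prop-2-en-1-one
Conditions: Ac2O (3.2 equiv), pyridine, CH2Cl2, 0 °C
Reagents that add atoms: acetic anhydride CC(=O)OC(C)=O
Why: O-Acylation should stop at the triacetate because the 2′-hydroxyl is chelated to the ketone and flanked by iodine, which leaves free the one hydroxyl needed later for boron binding.

Step 7
Reactants: 9 3-methylbut-1-yne
Product: 10 (E)-tributyl(3-methylbut-1-en-1-yl)stannane
Conditions: Bu3SnH, PdCl2(PPh3)2 (cat.), THF, 0 °C → rt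
Reagents that add atoms: tributyltin hydride CCCC[SnH](CCCC)CCCC
Why: Palladium-catalysed hydrostannation is a syn addition that should place tin on the unhindered terminal carbon, away from the isopropyl group, and so give the E-alkenylstannane (a minor internal isomer would be removed on purification).

Step 8
Reactants: 8 (E)-1-(4-acetoxy-2-hydroxy-3-iodophenyl)-3-(2,4-diacetoxyphenyl)prop-2-en-1-one; 10 (E)-tributyl(3-methylbut-1-en-1-yl)stannane
Product: 11 (E)-1-{4-acetoxy-2-hydroxy-3-[(E)-3-methylbut-1-en-1-yl]phenyl}-3-(2,4-diacetoxyphenyl)prop-2-en-1-one (dienophile)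
Conditions: Pd2(dba)3 (cat.), AsPh3, CuI (cat.), DMF, 55 °C
Reagents that add atoms: none
Why: Stille coupling runs without base and with retention of alkene geometry, so the acetates, the free phenol and the enone should survive, while AsPh3 and CuI speed transmetalation at the doubly ortho-substituted carbon.

Step 9
Reactants: 7 (E)-1-(2,4-dihydroxy-3-iodophenyl)-3-(2,4-dihydroxyphenyl)prop-2-en-1-one
Product: 12 (E)-1-(2,4-diacetoxy-3-iodophenyl)-3-(2,4-diacetoxyphenyl)prop-2-en-1-one
Conditions: Ac2O (excess), Et3N, DMAP (cat.), CH2Cl2, rt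
Reagents that add atoms: acetic anhydride CC(=O)OC(C)=O
Why: With DMAP catalysis and excess anhydride the chelated 2′-hydroxyl is acylated as well, which later keeps boron off this enone so that it cannot act as a dienophile.

Step 10
Reactants: 12 (E)-1-(2,4-diacetoxy-3-iodophenyl)-3-(2,4-diacetoxyphenyl)prop-2-en-1-one; 13 2-methylbut-3-en-2-ol
Product: 14 (E)-1-{2,4-diacetoxy-3-[(E)-3-hydroxy-3-methylbut-1-en-1-yl]phenyl}-3-(2,4-diacetoxyphenyl)prop-2-en-1-one
Conditions: Pd(OAc)2 (cat.), Bu4NCl, NaHCO3, DMF, 65 °C
Reagents that add atoms: none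
Why: In this ligand-free Heck reaction the aryl–palladium adds to the terminal alkene carbon and β-hydride elimination can only go towards the aryl side (the carbinol carbon has no hydrogen), which should give the E-styrenyl tertiary alcohol.

Step 11
Reactants: 14 (E)-1-{2,4-diacetoxy-3-[(E)-3-hydroxy-3-methylbut-1-en-1-yl]phenyl}-3-(2,4-diacetoxyphenyl)prop-2-en-1-one
Product: 15 (E)-1-{2,4-diacetoxy-3-[(E)-3-methylbuta-1,3-dien-1-yl]phenyl}-3-(2,4-diacetoxyphenyl)prop-2-en-1-one (diene)
Conditions: Burgess reagent, toluene, 50 °C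
Reagents that add atoms: none
Why: Burgess dehydration of the tertiary allylic alcohol (syn elimination through the sulfamate ester) can only remove a methyl hydrogen, which gives the 1,3-diene under neutral conditions that spare the acetates.

Step 12
Reactants: 11 (E)-1-{4-acetoxy-2-hydroxy-3-[(E)-3-methylbut-1-en-1-yl]phenyl}-3-(2,4-diacetoxyphenyl)prop-2-en-1-one; 15 (E)-1-{2,4-diacetoxy-3-[(E)-3-methylbuta-1,3-dien-1-yl]phenyl}-3-(2,4-diacetoxyphenyl)prop-2-en-1-one
Product: 18 (3″S,4″R,5″S)-endo cycloadduct heptaacetate (artonin C with seven acetates and the ortho-hydroxyl of the C4″ aroyl ring free), via boron chelate of the dienophile 16 (not isolated), via boron-bound cycloadduct 17 (not isolated)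
Conditions: (R)-VANOL (1.2 equiv), BH3·THF, AcOH, THF, rt, then volatiles removed; 11, then 15, PhCF3, rt; aq. NaHCO3 work-up
Reagents that add atoms: none
Why: The free 2′-hydroxyl of 11 displaces acetate from the diol–boron acetate and the ketone oxygen closes a six-membered chelate (16), which holds the enone s-cis and lowers its LUMO, so that diene 15 adds in a concerted, asynchronous [4+2] cycloaddition of normal electron demand. The closest known reaction type is the chiral diol/boron-promoted asymmetric Diels–Alder reaction of 2′-hydroxychalcones with 1-aryl-3-methylbuta-1,3-dienes, which itself copies the presumed biosynthesis of the mulberry-type adducts. The cyclohexene ring is closed by intermolecular [4+2] cycloaddition, suprafacial on both partners, in which the σ-bonds C5″–C6″ and C3″–C4″ and the ring double bond C1″=C2″ arise in one event. C4″ and C5″ carry aroyl and aryl trans because the E-enone geometry is transferred, C3″ is cis to the C4″ aroyl because the chelated carbonyl lies endo under the E-diene, and the absolute configuration of all three centres should come from the C2-symmetric diolate on boron, which screens one face of the enone. Regioselectivity (C6″ to the enone β-carbon) is secured by the matched directing effects of the 1-aryl and 3-methyl groups of the diene, and chemoselectivity by the fact that only 11 offers a free ortho-hydroxy ketone to boron, the enone of 15 being masked as its 2′-acetate and the styrenyl side chain of 11 being unactivated. Endo over exo selectivity is the least secured element, and any exo isomer would be removed by chromatography.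

Step 13
Reactants: 18 (3″S,4″R,5″S)-endo cycloadduct heptaacetate
Product: 19 artonin C
Conditions: K2CO3 (cat.), MeOH–THF, 0 °C, argon; pH 5 buffer
Reagents that add atoms: none
Why: Base-catalysed transesterification of the seven aryl acetates is fast at 0 °C, where the C4″ centre α to the ketone, the enone and the alkenes should stay untouched, and oxygen is excluded to protect the polyphenol.

**Compound list**

1 | 2,4-dihydroxyacetophenone | CC(=O)c1ccc(O)cc1O | starting material
2 | 1-(2,4-dihydroxy-3-iodophenyl)ethan-1-one | CC(=O)c1ccc(O)c(I)c1O | intermediate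
3 | 1-[2-hydroxy-3-iodo-4-(methoxymethoxy)phenyl]ethan-1-one | CC(=O)c1ccc(OCOC)c(I)c1O | intermediate
4 | 2,4-dihydroxybenzaldehyde | O=Cc1ccc(O)cc1O | starting material
5 | 2,4-bis(methoxymethoxy)benzaldehyde | COCOc1ccc(C=O)c(OCOC)c1 | intermediate
6 | (E)-3-[2,4-bis(methoxymethoxy)phenyl]-1-[2-hydroxy-3-iodo-4-(methoxymethoxy)phenyl]prop-2-en-1-one | COCOc1ccc(/C=C/C(=O)c2ccc(OCOC)c(I)c2O)c(OCOC)c1 | intermediate
7 | (E)-1-(2,4-dihydroxy-3-iodophenyl)-3-(2,4-dihydroxyphenyl)prop-2-en-1-one | O=C(/C=C/c1ccc(O)cc1O)c1ccc(O)c(I)c1O | intermediate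
8 | (E)-1-(4-acetoxy-2-hydroxy-3-iodophenyl)-3-(2,4-diacetoxyphenyl)prop-2-en-1-one | CC(=O)Oc1ccc(/C=C/C(=O)c2ccc(OC(C)=O)c(I)c2O)c(OC(C)=O)c1 | intermediate
9 | 3-methylbut-1-yne | CC(C)C#C | starting material
10 | (E)-tributyl(3-methylbut-1-en-1-yl)stannane | CCCC[Sn](CCCC)(CCCC)/C=C/C(C)C | intermediate
11 | (E)-1-{4-acetoxy-2-hydroxy-3-[(E)-3-methylbut-1-en-1-yl]phenyl}-3-(2,4-diacetoxyphenyl)prop-2-en-1-one (dienophile) | CC(=O)Oc1ccc(/C=C/C(=O)c2ccc(OC(C)=O)c(/C=C/C(C)C)c2O)c(OC(C)=O)c1 | intermediate
12 | (E)-1-(2,4-diacetoxy-3-iodophenyl)-3-(2,4-diacetoxyphenyl)prop-2-en-1-one | CC(=O)Oc1ccc(/C=C/C(=O)c2ccc(OC(C)=O)c(I)c2OC(C)=O)c(OC(C)=O)c1 | intermediate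
13 | 2-methylbut-3-en-2-ol | CC(C)(O)C=C | starting material
14 | (E)-1-{2,4-diacetoxy-3-[(E)-3-hydroxy-3-methylbut-1-en-1-yl]phenyl}-3-(2,4-diacetoxyphenyl)prop-2-en-1-one | CC(=O)Oc1ccc(/C=C/C(=O)c2ccc(OC(C)=O)c(/C=C/C(C)(C)O)c2OC(C)=O)c(OC(C)=O)c1 | intermediate
15 | (E)-1-{2,4-diacetoxy-3-[(E)-3-methylbuta-1,3-dien-1-yl]phenyl}-3-(2,4-diacetoxyphenyl)prop-2-en-1-one (diene) | CC(=O)Oc1ccc(/C=C/C(=O)c2ccc(OC(C)=O)c(/C=C/C(C)=C)c2OC(C)=O)c(OC(C)=O)c1 | intermediate
16 | spiroborate in which boron carries the (R)-VANOL diolate and is chelated by the 2′-phenoxide and the ketone oxygen of 11 (axial chirality of the diolate not encoded in the SMILES) | CC(=O)Oc1ccc(/C=C/C2=[O+][B-]3(Oc4c(/C=C/C(C)C)c(OC(C)=O)ccc24)Oc2c(-c4c(O3)c5ccccc5cc4-c4ccccc4)c(-c4ccccc4)cc4ccccc24)c(OC(C)=O)c1 | intermediate (not isolated)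
17 | the same spiroborate chelate on the (3″S,4″R,5″S)-endo cycloadduct (axial chirality of the diolate not encoded in the SMILES) | CC1=C[C@H](c2c(OC(C)=O)ccc(C(=O)/C=C/c3ccc(OC(C)=O)cc3OC(C)=O)c2OC(C)=O)[C@H](C2=[O+][B-]3(Oc4c(/C=C/C(C)C)c(OC(C)=O)ccc24)Oc2c(-c4c(O3)c5ccccc5cc4-c4ccccc4)c(-c4ccccc4)cc4ccccc24)[C@@H](c2ccc(OC(C)=O)cc2OC(C)=O)C1 | intermediate (not isolated)
18 | 1-methylcyclohex-1-ene bearing (3S)-3-{2,6-diacetoxy-3-[(E)-3-(2,4-diacetoxyphenyl)prop-2-enoyl]phenyl}, (4R)-4-{4-acetoxy-2-hydroxy-3-[(E)-3-methylbut-1-en-1-yl]benzoyl} (cis to the C3 aryl) and (5S)-5-(2,4-diacetoxyphenyl) (trans to the C4 aroyl) | CC1=C[C@H](c2c(OC(C)=O)ccc(C(=O)/C=C/c3ccc(OC(C)=O)cc3OC(C)=O)c2OC(C)=O)[C@H](C(=O)c2ccc(OC(C)=O)c(/C=C/C(C)C)c2O)[C@@H](c2ccc(OC(C)=O)cc2OC(C)=O)C1 | intermediate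
19 | artonin C: 1-methylcyclohex-1-ene bearing (3S)-3-{2,6-dihydroxy-3-[(E)-3-(2,4-dihydroxyphenyl)prop-2-enoyl]phenyl}, (4R)-4-{2,4-dihydroxy-3-[(E)-3-methylbut-1-en-1-yl]benzoyl} and (5S)-5-(2,4-dihydroxyphenyl) | CC1=C[C@H](c2c(O)ccc(C(=O)/C=C/c3ccc(O)cc3O)c2O)[C@H](C(=O)c2ccc(O)c(/C=C/C(C)C)c2O)[C@@H](c2ccc(O)cc2O)C1 | target

**Step count and risks**

Total step count: 13. Longest linear sequence: 9 steps (steps 1, 2, 4, 5, 9, 10, 11, 12, 13).

The three steps most likely to fail:

Step 12. The process at risk is discrimination between the endo and exo modes and between the two enone faces; a slow cycloaddition at the hindered diene could also let the diene oligomerise. The fallback gives up catalyst control of absolute configuration. Starting again from 11 and 15, the cycloaddition is run with a heterogeneous electron-transfer catalyst, zerovalent silver nanoparticles on SiO2 in CH2Cl2 at about 50 °C, which should favour the endo mode but gives the racemate, that is 18 together with its mirror image ent-18 F1. Preparative chromatography on a chiral stationary phase then returns enantiopure 18, from which step 13 continues.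

Step 10. The process at risk is alkene insertion at the doubly ortho-substituted aryl–palladium, which may be slow enough for the activated 2′-acetate to be lost under the basic conditions. The fallback sets out from 12 and uses a base-free Stille coupling (Pd2(dba)3, AsPh3, CuI, DMF) with (E)-tributyl(3-methylbuta-1,3-dien-1-yl)stannane F2, which is made by palladium-catalysed hydrostannation of commercial 2-methylbut-1-en-3-yne with Bu3SnH. This brings in the complete diene in one coupling and rejoins the route at 15, leaving out 14.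

Step 8. The process at risk is transmetalation next to the free 2′-hydroxyl, with competing protodestannylation of 10 or reduction of the iodide. The fallback reverses the order of coupling and protection. From 7, a Suzuki–Miyaura coupling (Pd(OAc)2, SPhos, K3PO4, THF–H2O, 45 °C) with (E)-4,4,5,5-tetramethyl-2-(3-methylbut-1-en-1-yl)-1,3,2-dioxaborolane F3 (from 9 and pinacolborane, Cp2Zr(H)Cl cat.) should give the free chalcone (E)-1-{2,4-dihydroxy-3-[(E)-3-methylbut-1-en-1-yl]phenyl}-3-(2,4-dihydroxyphenyl)prop-2-en-1-one F4. Triacetylation of F4 as in step 6 (Ac2O, pyridine, 0 °C) rejoins the route at 11.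

Further compounds
F1 | step 12 | ent-18, the (3″R,4″S,5″R) mirror image of cycloadduct 18 | CC1=C[C@@H](c2c(OC(C)=O)ccc(C(=O)/C=C/c3ccc(OC(C)=O)cc3OC(C)=O)c2OC(C)=O)[C@@H](C(=O)c2ccc(OC(C)=O)c(/C=C/C(C)C)c2O)[C@H](c2ccc(OC(C)=O)cc2OC(C)=O)C1
F2 | step 10 | (E)-tributyl(3-methylbuta-1,3-dien-1-yl)stannane | CCCC[Sn](CCCC)(CCCC)/C=C/C(C)=C
F3 | step 8 | (E)-4,4,5,5-tetramethyl-2-(3-methylbut-1-en-1-yl)-1,3,2-dioxaborolane | CC(C)/C=C/B1OC(C)(C)C(C)(C)O1
F4 | step 8 | (E)-1-{2,4-dihydroxy-3-[(E)-3-methylbut-1-en-1-yl]phenyl}-3-(2,4-dihydroxyphenyl)prop-2-en-1-one | O=C(/C=C/c1ccc(O)cc1O)c1ccc(O)c(/C=C/C(C)C)c1O
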